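## Analysis of the target

The target 14 is a flavonol, a 2-aryl-3-hydroxy-4H-chromen-4-one. Its benzo ring A (C4a, C5, C6, C7, C8, C8a) is fused to the pyranone ring C (O1, C2, C3, C4), and the 3,4-dihydroxyphenyl ring B sits on C2. The molecule has no stereocenter, so the task is one of substitution pattern only. Ring A is hexasubstituted and carries four contiguous oxygens, a hydroxyl on C5 and methoxyls on C6, C7 and C8, so that of the seven exocyclic oxygens four must end as free hydroxyls (C3, C5, C3', C4') and three as methyl ethers (C6, C7, C8). The difficulty lies in building the crowded oxygenation of ring A and then telling seven similar oxygens apart. The sensitive parts are the catechol of ring B and the 3-hydroxy enol of ring C, both easily oxidised as their anions, and C2 of the pyranone, which accepts hard nucleophiles with opening of ring C. The plan rests on one observation: without the oxygens on C6 and C8, 14 has the carbon–oxygen skeleton of quercetin 1, and C6 and C8 are the two CH carbons of ring A that lie ortho or para to all three ring A oxygens (on C5, C7 and C8a). The hydroxyls that must stay free also fall into two addressable pairs: a vicinal pair on ring B that can be bridged, and a pair flanking the C4 carbonyl (C3 and C5) that can be reached by chelation.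

## Retrosynthetic reasoning

**14 to 12.** The last operation uncovers the hydroxyls on C3 and C5, so the first cut is in the two O–CH3 bonds at these positions, leading back to the pentamethyl ether 12. These are the only methoxyls next to the C4 carbonyl. A chelating Lewis acid on the carbonyl oxygen reaches the C5 oxygen through a six-membered chelate and the C3 oxygen through a five-membered one; the methoxyls on C6, C7 and C8 have no such neighbour. The forward step must remove exactly two of five methyl groups, expected in the order C5 then C3, through the monophenol 13. The gain is that every oxygen on rings A and C can travel as a methyl ether until the end.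

**12 to 11.** The free catechol of 12 is traced back to the cyclic diphenylmethylene ketal 11 by cutting the two O–C bonds at the ketal carbon. The ketal is removed before the Lewis acid step, not after it, because a diaryl ketal would ionise under an aluminium halide and that step would have no defined product. Aqueous Brønsted acid leaves aryl methyl ethers alone.

**11 to 8 and 9.** This is the strategic cut: the aryl–oxygen bonds at C6 and C8. These two oxygens are the only ones quercetin 1 lacks, and their carbons are where a halogen goes without any directing device. The forward reaction is a twofold copper-mediated substitution of the aryl bromides of 8 by sodium methoxide 9, one equivalent of 9 for each bromine, passing through a monobromo intermediate 10. It must form two hindered C–O bonds without reducing the C–Br bonds and without destroying ring C. No ring is formed, and the step delivers the full oxygen pattern of ring A in one operation.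

**8 to 6.** The two C–Br bonds are cut to give the trimethyl ether 6. The forward reaction is electrophilic bromination. It must touch only C6 and C8 (through the monobromide 7) and leave ring B and C3 alone. The three oxygen donors of ring A and the methoxyl blocking C3 secure this.

**6 to 3.** The three O–CH3 bonds at C3, C5 and C7 are cut to give the triol 3. The C7 methyl is part of the target. The C3 and C5 methyls are protecting groups: they keep the substrate of the copper step neutral, so no phenoxide deactivates the ring or exposes the enol to oxidation, they block C3 against the brominating agent, and they are the two that chelation can later remove. Exhaustive methylation is chosen over selective methylation, so the forward step needs no selectivity. It passes through the partly methylated 4 and 5.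

**3 to 1 and 2.** The two O–C bonds of the ketal are cut to give quercetin 1 and dichlorodiphenylmethane 2. Only the vicinal hydroxyls on C3' and C4' can close a five-membered dioxole with one carbon, so the catechol is singled out by geometry. The whole carbon skeleton and five of the seven oxygens are bought in 1.

## Alternatives that were turned down

**Alternative 1:** The cut is the C4a–C8a bond, so ring A is made from an open chain. The precursor is methyl 8-(benzyloxy)-2,4-dimethoxy-3,5,7-trioxooctanoate A2, which already holds the future C6 and C8 methoxyls. With an alkoxide base, the methylene between the C5 and C7 ketones of A2 attacks the ester carbon in a Claisen cyclisation. Loss of the ester alkoxide and enolisation give the acylphloroglucinol 2-(benzyloxy)-1-(2,4,6-trihydroxy-3,5-dimethoxyphenyl)ethan-1-one A1.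
- For: both extra oxygens come with the chain, so no halogenation and no metal-mediated C–O coupling is needed. A1 is symmetric, so closing ring C later raises no regiochemical question. On certainty of the ring A pattern this plan is at least as strong as the chosen one.
- Against: A2 is a tetracarbonyl compound with two α-methoxy ketone units. Its preparation is a multistep problem, and it can fold in other ways (aldol attack of C2 on the C7 ketone to a resorcylate, or lactonisation to a pyranone). After A1, rings C and B are still missing: the C4 hydroxyl must be methylated selectively, a protected dihydroxybenzoyl unit attached, ring C closed (Allan–Robinson or Baker–Venkataraman type) and the protecting groups removed.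
- Comparison: it would take well over ten steps to reach what the chosen route reaches in six. The chosen route buys rings A, B and C in 1 and spends its risk on two C–O bonds.

**Alternative 2:** The cuts are the C1'–C2' and C5'–C6' bonds, so ring B is grown last. The dienophile is 3-(benzyloxy)-2-ethynyl-5,6,7,8-tetramethoxy-4H-chromen-4-one A4 and the diene is 2,3-bis(trimethylsilyloxy)buta-1,3-diene A5. A Diels–Alder reaction gives the 1,4-cyclohexadiene 3-(benzyloxy)-2-[4,5-bis(trimethylsilyloxy)cyclohexa-1,4-dien-1-yl]-5,6,7,8-tetramethoxy-4H-chromen-4-one A3. Dehydrogenation, desilylation, cleavage of the C5 methyl ether and debenzylation would follow.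
- For: the diene is symmetric, so there is no regiochemistry. The alkyne is conjugated through C2=C3 to the C4 carbonyl and is therefore activated. The C3 oxygen is carried as a benzyl ether, so the end game needs only the easy C5 demethylation and a hydrogenolysis. On that point it is stronger than the chosen route, which must cleave a C3 methyl ether.
- Against: the ring-forming step is spent on ring B, the simplest part of the molecule. The four contiguous oxygens of ring A must all be assembled beforehand in A4, by a long linear sequence through a pentaoxygenated acetophenone, the chromone, C3 oxygenation and C2 alkynylation. The C3 alkoxy group donates into the enone and lowers the dienophilicity of A4. A5 and the bis(silyl enol ether) A3 are moisture-sensitive and must survive an oxidation.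
- Comparison: the chosen route offers the ring A pattern in a single step on a purchased skeleton, at the price of a less comfortable final demethylation.

**Alternative 3:** The cuts are three bonds of ring C: C4a–C4, C4–C3 and O1–C2. The components are 2-iodo-3,4,5,6-tetramethoxyphenol A7, carbon monoxide A9 and 4-ethynyl-1,2-bis(benzyloxy)benzene A8, joined in a palladium-catalysed carbonylative coupling in an amine base. Zerovalent palladium adds into the C–I bond, A9 inserts to an acylpalladium species of divalent palladium, coupling with A8 gives an alkynone, and 6-endo oxa-Michael closure gives 3',4'-bis(benzyloxy)-5,6,7,8-tetramethoxyflavone A6.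
- For: it is the most convergent plan, making three bonds and ring C in one step from two halves. On convergence it is stronger than the chosen linear route.
- Against: A6 has hydrogen on C3. The C3 oxygen of 14 is absent and would have to be introduced afterwards by oxidation of an electron-rich flavone, which costs steps and has uncertain selectivity. A7 is a hexasubstituted benzene, so making it restates the ring A problem, and oxidative addition into so electron-rich and doubly ortho-substituted an iodide is slow. 5-Exo closure to an aurone competes with the 6-endo mode. The C5 demethylation and the debenzylation remain.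
- Comparison: the chosen route starts with the C3 oxygen and ring C already in place and needs no aromatic building block beyond 1.

Key step: step 4

Assumption: commercial quercetin is dried to the anhydrous form before use, and in steps 3 and 4 the less hindered C8 is taken to react before C6, the reverse order leading to the same isolated products 8 and 11.

## Route

Step 1
Reactants: 1 quercetin; 2 dichlorodiphenylmethane
Product: 3 2-(2,2-diphenyl-1,3-benzodioxol-5-yl)-3,5,7-trihydroxy-4H-chromen-4-one
Conditions: Ph2CCl2 (1.5 equiv), Ph2O, 175 °C, N2 sweep
Reagents that add atoms: none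
Why: Thermal ketalisation of a catechol by a geminal dichloride, with ionisation to a diaryl-stabilised cation and loss of two HCl. Only the vicinal C3' and C4' hydroxyls can close the five-membered dioxole, and a single ether formed at any other hydroxyl would be an α-chloro ether that reverts on work-up.

Step 2
Reactants: 3 2-(2,2-diphenyl-1,3-benzodioxol-5-yl)-3,5,7-trihydroxy-4H-chromen-4-one
Product: 6 2-(2,2-diphenyl-1,3-benzodioxol-5-yl)-3,5,7-trimethoxy-4H-chromen-4-one, via 7-O-methyl ether 4 (not isolated), via 3,7-di-O-methyl ether 5 (not isolated)
Conditions: Me2SO4 (6 equiv), K2CO3 (8 equiv), acetone, reflux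
Reagents that add atoms: dimethyl sulfate, COS(=O)(=O)OC
Why: Williamson O-methylation of the phenoxides and the enolate oxygen, one methyl group from each molecule of dimethyl sulfate. The hydroxyls should react in order of acidity (C7, then C3, then the hydrogen-bonded C5), and the last needs the excess reagent and prolonged reflux. The ketal is inert to base.

Step 3
Reactants: 6 2-(2,2-diphenyl-1,3-benzodioxol-5-yl)-3,5,7-trimethoxy-4H-chromen-4-one
Product: 8 6,8-dibromo-2-(2,2-diphenyl-1,3-benzodioxol-5-yl)-3,5,7-trimethoxy-4H-chromen-4-one, via monobromide 7 (not isolated)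
Conditions: NBS (2.2 equiv), DMF, 0 °C to rt, dark
Reagents that add atoms: N-bromosuccinimide, O=C1CCC(=O)N1Br
Why: Electrophilic aromatic bromination. C6 and C8 are each ortho or para to three oxygen donors (on C5, C7 and C8a), whereas ring B has two donors and is conjugated to the electron-poor pyranone, and C3 is blocked by its methoxyl. The neutral conditions (succinimide as by-product) spare the acid-labile ketal.

Step 4
Reactants: 8 6,8-dibromo-2-(2,2-diphenyl-1,3-benzodioxol-5-yl)-3,5,7-trimethoxy-4H-chromen-4-one; 9 sodium methoxide
Product: 11 2-(2,2-diphenyl-1,3-benzodioxol-5-yl)-3,5,6,7,8-pentamethoxy-4H-chromen-4-one, via monobromo tetramethyl ether 10 (not isolated)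
Conditions: NaOMe (25% in MeOH, 20 equiv), CuBr (0.5 equiv), dry DMF, 110 °C (sealed vessel), Ar
Reagents that add atoms: sodium methoxide, C[O-].[Na+]
Why: This is an Ullmann-type copper-mediated methoxylation of aryl bromides, a reaction type known for 6,8-dibromo-5,7-dimethoxyflavones. Methoxide and CuBr form a methoxycuprate of monovalent copper, which adds oxidatively into a C–Br bond to give an aryl species of trivalent copper; reductive elimination then forms the aryl–OMe bond and returns monovalent copper. The cycle runs twice, first at C8 and then at C6 by way of 10, so two equivalents of sodium methoxide are consumed, one entered as reactant 9 and one as the added reagent. The step closes no ring and creates no stereocenter; it forms only the C6–O and C8–O bonds. No site selectivity is asked of it, because the two bromines are the only carbon–halogen bonds in 8 and both are to be replaced, their positions having been fixed in step 3 by the oxygens on C5, C7 and C8a. What it does need is substitution over hydrodebromination and over destruction of ring C by attack at C2. A high methoxide concentration and exclusion of air serve the first, helped by the fact that 8 has no acidic hydroxyl and so stays neutral rather than becoming a deactivated phenoxide. Exclusion of water serves the second, since methoxide addition at C2 is reversible whereas hydroxide would cleave the opened diketone irreversibly, and the ketal and the methyl ethers are stable to the base.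

Step 5
Reactants: 11 2-(2,2-diphenyl-1,3-benzodioxol-5-yl)-3,5,6,7,8-pentamethoxy-4H-chromen-4-one
Product: 12 2-(3,4-dihydroxyphenyl)-3,5,6,7,8-pentamethoxy-4H-chromen-4-one
Conditions: AcOH–H2O (4:1), reflux, N2
Reagents that add atoms: none
Why: Acid hydrolysis of a diaryl ketal. Protonation and ring opening give a diphenyl-stabilised oxocarbenium ion that water traps, releasing benzophenone and the catechol. Aryl methyl ethers and the flavone core are stable to hot aqueous acetic acid.

Step 6
Reactants: 12 2-(3,4-dihydroxyphenyl)-3,5,6,7,8-pentamethoxy-4H-chromen-4-one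
Product: 14 2-(3,4-dihydroxyphenyl)-3,5-dihydroxy-6,7,8-trimethoxy-4H-chromen-4-one (3,5,3',4'-tetrahydroxy-6,7,8-trimethoxyflavone), via 5-hydroxy tetramethyl ether 13 (not isolated)
Conditions: AlCl3 (anhydrous, 12 equiv), MeCN, 70 °C; then 2% aq HCl, 70 °C
Reagents that add atoms: none
Why: Chelation-controlled Lewis acid cleavage of aryl methyl ethers. Aluminium bound to the C4 carbonyl oxygen also binds the C5 oxygen (six-membered chelate) and then the C3 oxygen (five-membered chelate), and chloride removes each activated methyl group as chloromethane by SN2 attack. The methoxyls on C6, C7 and C8 have no neighbouring carbonyl and should stay, and the free catechol only consumes extra AlCl3; warm dilute HCl breaks the aluminium chelates.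

## Compound list

1 | quercetin, 2-(3,4-dihydroxyphenyl)-3,5,7-trihydroxy-4H-chromen-4-one | O=c1c(O)c(-c2ccc(O)c(O)c2)oc2cc(O)cc(O)c12 | starting material
2 | dichlorodiphenylmethane | ClC(Cl)(c1ccccc1)c1ccccc1 | starting material
3 | 2-(2,2-diphenyl-1,3-benzodioxol-5-yl)-3,5,7-trihydroxy-4H-chromen-4-one | O=c1c(O)c(-c2ccc3OC(c4ccccc4)(c4ccccc4)Oc3c2)oc2cc(O)cc(O)c12 | intermediate
4 | 2-(2,2-diphenyl-1,3-benzodioxol-5-yl)-3,5-dihydroxy-7-methoxy-4H-chromen-4-one | O=c1c(O)c(-c2ccc3OC(c4ccccc4)(c4ccccc4)Oc3c2)oc2cc(OC)cc(O)c12 | intermediate
5 | 2-(2,2-diphenyl-1,3-benzodioxol-5-yl)-5-hydroxy-3,7-dimethoxy-4H-chromen-4-one | O=c1c(OC)c(-c2ccc3OC(c4ccccc4)(c4ccccc4)Oc3c2)oc2cc(OC)cc(O)c12 | intermediate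
6 | 2-(2,2-diphenyl-1,3-benzodioxol-5-yl)-3,5,7-trimethoxy-4H-chromen-4-one | COc1cc(OC)c2c(=O)c(OC)c(-c3ccc4OC(c5ccccc5)(c5ccccc5)Oc4c3)oc2c1 | intermediate
7 | 8-bromo-2-(2,2-diphenyl-1,3-benzodioxol-5-yl)-3,5,7-trimethoxy-4H-chromen-4-one | COc1cc(OC)c2c(=O)c(OC)c(-c3ccc4OC(c5ccccc5)(c5ccccc5)Oc4c3)oc2c1Br | intermediate
8 | 6,8-dibromo-2-(2,2-diphenyl-1,3-benzodioxol-5-yl)-3,5,7-trimethoxy-4H-chromen-4-one | COc1c(Br)c(OC)c2c(=O)c(OC)c(-c3ccc4OC(c5ccccc5)(c5ccccc5)Oc4c3)oc2c1Br | intermediate
9 | sodium methoxide | C[O-].[Na+] | starting material
10 | 6-bromo-2-(2,2-diphenyl-1,3-benzodioxol-5-yl)-3,5,7,8-tetramethoxy-4H-chromen-4-one | COc1c(Br)c(OC)c2c(=O)c(OC)c(-c3ccc4OC(c5ccccc5)(c5ccccc5)Oc4c3)oc2c1OC | intermediate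
11 | 2-(2,2-diphenyl-1,3-benzodioxol-5-yl)-3,5,6,7,8-pentamethoxy-4H-chromen-4-one | COc1c(OC)c(OC)c2c(=O)c(OC)c(-c3ccc4OC(c5ccccc5)(c5ccccc5)Oc4c3)oc2c1OC | intermediate
12 | 2-(3,4-dihydroxyphenyl)-3,5,6,7,8-pentamethoxy-4H-chromen-4-one | COc1c(OC)c(OC)c2c(=O)c(OC)c(-c3ccc(O)c(O)c3)oc2c1OC | intermediate
13 | 2-(3,4-dihydroxyphenyl)-5-hydroxy-3,6,7,8-tetramethoxy-4H-chromen-4-one | COc1c(OC)c(O)c2c(=O)c(OC)c(-c3ccc(O)c(O)c3)oc2c1OC | intermediate
14 | 2-(3,4-dihydroxyphenyl)-3,5-dihydroxy-6,7,8-trimethoxy-4H-chromen-4-one (3,5,3',4'-tetrahydroxy-6,7,8-trimethoxyflavone) | COc1c(OC)c(O)c2c(=O)c(O)c(-c3ccc(O)c(O)c3)oc2c1OC | target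

## Step count and least certain steps

Total step count: 6. Longest linear sequence: 6 steps (the route is fully linear, 1 to 14).

**Step 4 (key step).** The likely failures are reductive loss of bromine and stalling after the first substitution. Reduction would come from a CuH species formed by β-hydride loss from the CuOMe intermediate. Stalling would arise because the remaining bromide is flanked by two alkoxy groups on a ring that has become more electron-rich. Prolonged heating in methoxide can also open ring C. The fallback changes the C–O coupling into a C–B route; it sets out from 8 and returns at 11. Twofold Miyaura borylation of 8 (B2pin2, Pd(OAc)2, SPhos, KOAc, dioxane, 100 °C) should give 2-(2,2-diphenyl-1,3-benzodioxol-5-yl)-3,5,7-trimethoxy-6,8-bis(4,4,5,5-tetramethyl-1,3,2-dioxaborolan-2-yl)-4H-chromen-4-one F1. Oxidation of both C–B bonds (H2O2, aq NaHCO3, THF, 0 °C to rt) should then give 2-(2,2-diphenyl-1,3-benzodioxol-5-yl)-6,8-dihydroxy-3,5,7-trimethoxy-4H-chromen-4-one F2, and O-methylation of its two new phenols (Me2SO4, K2CO3, acetone, reflux) leads to 11.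

**Step 6.** The likely failures are over-demethylation at C6 and incomplete cleavage at C3. Once the C5 oxygen is bound to aluminium as a phenoxide, it can form a second chelate with the C6 methoxyl and activate it. The C3 ether is the slower of the two wanted cleavages. The fallback avoids methyl ethers on C3 and C5 altogether; it sets out from 3 and returns at 14. One equivalent of MeI with K2CO3 in DMF at room temperature should methylate only the most acidic hydroxyl and give 4, isolated this time. BnBr and K2CO3 in DMF should then benzylate the C3 hydroxyl while the hydrogen-bonded C5 hydroxyl stays free, giving 3-(benzyloxy)-2-(2,2-diphenyl-1,3-benzodioxol-5-yl)-5-hydroxy-7-methoxy-4H-chromen-4-one F3. NBS in DMF should give 3-(benzyloxy)-6,8-dibromo-2-(2,2-diphenyl-1,3-benzodioxol-5-yl)-5-hydroxy-7-methoxy-4H-chromen-4-one F4. NaOMe and CuBr in DMF–MeOH, with the C5 hydroxyl carried as its phenoxide, should give 3-(benzyloxy)-2-(2,2-diphenyl-1,3-benzodioxol-5-yl)-5-hydroxy-6,7,8-trimethoxy-4H-chromen-4-one F5. Hydrogenolysis (H2, Pd/C, THF–MeOH) finally removes the benzyl ether and the diphenylmethylene ketal together and gives 14.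

**Step 3.** The likely failures are competing bromination of ring B at C6' (para to the C3' oxygen) and unequal reaction at the two ring A positions, which would leave monobromide beside over-brominated material. The fallback uses a free phenol as the director; it sets out from 3 and returns at 8. The methylation is stopped at the chelated stage (Me2SO4, 2.2 equiv, K2CO3, acetone, rt) and 5 is isolated. NBS (2.0 equiv, DMF, 0 °C) should then brominate ortho and para to the free C5 hydroxyl, which raises the reactivity of ring A further above that of ring B, giving 6,8-dibromo-2-(2,2-diphenyl-1,3-benzodioxol-5-yl)-5-hydroxy-3,7-dimethoxy-4H-chromen-4-one F6. Forcing methylation of the C5 hydroxyl (Me2SO4, K2CO3, DMF, 60 °C) returns to 8.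

**Step 5.** The likely failures are incomplete hydrolysis, because the lipophilic ketal dissolves poorly in aqueous acid, and air oxidation of the liberated catechol at reflux. The fallback cleaves the ketal by reduction and not by hydrolysis; it sets out from 11 and returns at 12. Hydrogenolysis (H2, Pd/C, THF–MeOH, rt) cleaves the two benzylic C–O bonds of the ketal and gives 12 directly. It makes no compound outside the compound list (F0).

## Further compounds

F1 | step 4 | 2-(2,2-diphenyl-1,3-benzodioxol-5-yl)-3,5,7-trimethoxy-6,8-bis(4,4,5,5-tetramethyl-1,3,2-dioxaborolan-2-yl)-4H-chromen-4-one | COc1c(B2OC(C)(C)C(C)(C)O2)c(OC)c2c(=O)c(OC)c(-c3ccc4OC(c5ccccc5)(c5ccccc5)Oc4c3)oc2c1B1OC(C)(C)C(C)(C)O1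
F2 | step 4 | 2-(2,2-diphenyl-1,3-benzodioxol-5-yl)-6,8-dihydroxy-3,5,7-trimethoxy-4H-chromen-4-one | COc1c(O)c(OC)c2c(=O)c(OC)c(-c3ccc4OC(c5ccccc5)(c5ccccc5)Oc4c3)oc2c1O
F3 | step 6 | 3-(benzyloxy)-2-(2,2-diphenyl-1,3-benzodioxol-5-yl)-5-hydroxy-7-methoxy-4H-chromen-4-one | COc1cc(O)c2c(=O)c(OCc3ccccc3)c(-c3ccc4OC(c5ccccc5)(c5ccccc5)Oc4c3)oc2c1
F4 | step 6 | 3-(benzyloxy)-6,8-dibromo-2-(2,2-diphenyl-1,3-benzodioxol-5-yl)-5-hydroxy-7-methoxy-4H-chromen-4-one | COc1c(Br)c(O)c2c(=O)c(OCc3ccccc3)c(-c3ccc4OC(c5ccccc5)(c5ccccc5)Oc4c3)oc2c1Br
F5 | step 6 | 3-(benzyloxy)-2-(2,2-diphenyl-1,3-benzodioxol-5-yl)-5-hydroxy-6,7,8-trimethoxy-4H-chromen-4-one | COc1c(OC)c(O)c2c(=O)c(OCc3ccccc3)c(-c3ccc4OC(c5ccccc5)(c5ccccc5)Oc4c3)oc2c1OC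
F6 | step 3 | 6,8-dibromo-2-(2,2-diphenyl-1,3-benzodioxol-5-yl)-5-hydroxy-3,7-dimethoxy-4H-chromen-4-one | COc1c(Br)c(O)c2c(=O)c(OC)c(-c3ccc4OC(c5ccccc5)(c5ccccc5)Oc4c3)oc2c1Br
F0 | step 5 | none | none
A1 | alternative 1 | 2-(benzyloxy)-1-(2,4,6-trihydroxy-3,5-dimethoxyphenyl)ethan-1-one | COc1c(O)c(OC)c(O)c(C(=O)COCc2ccccc2)c1O
A2 | alternative 1 | methyl 8-(benzyloxy)-2,4-dimethoxy-3,5,7-trioxooctanoate | COC(=O)C(OC)C(=O)C(OC)C(=O)CC(=O)COCc1ccccc1
A3 | alternative 2 | 3-(benzyloxy)-2-[4,5-bis(trimethylsilyloxy)cyclohexa-1,4-dien-1-yl]-5,6,7,8-tetramethoxy-4H-chromen-4-one | COc1c(OC)c(OC)c2c(=O)c(OCc3ccccc3)c(C3=CCC(O[Si](C)(C)C)=C(O[Si](C)(C)C)C3)oc2c1OC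
A4 | alternative 2 | 3-(benzyloxy)-2-ethynyl-5,6,7,8-tetramethoxy-4H-chromen-4-one | COc1c(OC)c(OC)c2c(=O)c(OCc3ccccc3)c(C#C)oc2c1OC
A5 | alternative 2 | 2,3-bis(trimethylsilyloxy)buta-1,3-diene | C=C(O[Si](C)(C)C)C(=C)O[Si](C)(C)C
A6 | alternative 3 | 3',4'-bis(benzyloxy)-5,6,7,8-tetramethoxyflavone | COc1c(OC)c(OC)c2c(=O)cc(-c3ccc(OCc4ccccc4)c(OCc4ccccc4)c3)oc2c1OC
A7 | alternative 3 | 2-iodo-3,4,5,6-tetramethoxyphenol | COc1c(O)c(I)c(OC)c(OC)c1OC
A8 | alternative 3 | 4-ethynyl-1,2-bis(benzyloxy)benzene | C#Cc1ccc(OCc2ccccc2)c(OCc2ccccc2)c1
A9 | alternative 3 | carbon monoxide | [C-]#[O+]
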